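Late in a run of this flask, the balance with the dormant form, taken by itself, holds 93.8% of the electrophile charged as dormant form, more than the 90% I wanted. But that relaxation has a rate constant of 0.0149 s⁻¹, so by itself it reaches 78.1% in the time allowed. My decision for the next run was how much nucleophile to charge to close that gap.

electrophile 0.25 M; solid base 0.125 M; time 2.0 min

    electrophile + nucleophile → acid set free + product (k1 = 0.072 M⁻¹ s⁻¹)
    nucleophile + acid set free ⇌ protonated nucleophile, settled at all times (K2 = 3800 M⁻¹)
    acid set free + free base ⇌ salt of the base (K3 = 12 M⁻¹, k3 = 3.2 M⁻¹ s⁻¹)
    electrophile ⇌ dormant form (K4 = 15, k4 = 0.014 s⁻¹)
    solid base ⇌ free base, rate k5*(cs5 - [free base]) while solid is left; crystals form when [free base] > cs5 (cs5 = 15 mM, k5 = 0.043 s⁻¹)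

1. the concentration of nucleophile at which the part of the electrophile that has reacted at 2.0 min is just 90%, in M

Electrophile leaves by two routes: forward into the dormant form at 0.014 s⁻¹, and by capture with the pseudo-first-order constant 0.072 M⁻¹ s⁻¹ times [nucleophile]. The two are equal at the crossing concentration, the forward dormant constant over the capture constant, 0.194 M. Leaving 10.0% of the electrophile in 2.0 min, with the return from the dormant form ignored, takes a total loss constant of 0.0192 s⁻¹. The dormant route supplies 0.014 s⁻¹, so capture had to supply 0.00519 s⁻¹, which means a mean free [nucleophile] of 0.0721 M, below the crossing. On that reckoning capture takes 0.0608 M of electrophile. I counted two nucleophiles for each captured electrophile, one for the product and one for the acid set free, because the constant for acid on nucleophile is far larger than the one for acid on free base. That makes a spend of 0.122 M, and a level falling steadily by that amount has its mean 0.0608 M below the charge, so I committed to a charge of 0.133 M and left the solid base as charged.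

The forecast put the need at 1.8 M, holding that "the nucleophile must be well over 1 M to hold the dormant share to about 10%".

This flask needed 0.243 M, more than my charge and less than the forecast's. At that charge it began above the crossing of 0.194 M, but 69.5% of the nucleophile was still free after 0.200 min, which is 0.169 M, already under the crossing. At 2.00 min, the forward step to the dormant form was using electrophile 3.4 times as fast as capture.

(The constants are invented; the run is a simulation.)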